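## Analysis of the target

Compound 15 is a flavone, a 4H-chromen-4-one (rings A and C) that carries a 2,4,5-trimethoxyphenyl group (ring B) on C2 and a methoxy group on C3. It has no stereocenter, so the whole task is the substitution pattern. Ring A is fully substituted and bears oxygen on every carbon from C5 to C8a in three different states: free hydroxyl at C5 and C7, methoxy at C6 and C8, and the ring oxygen O1 at C8a. The sensitive parts are the electron-rich 5,7-dihydroxy-6,8-dimethoxy ring, which oxidises easily once the phenols are free, and the pyranone, whose C2 accepts hard nucleophiles with ring opening; the phenols are therefore carried as benzyl ethers, which also keeps them distinct from the six methyl ethers, and are freed last. The difficulty is a hexasubstituted arene with five contiguous, differentiated oxygens, together with a heteroatom at C3 that has to be placed while ring C is made. The plan rests on the fact that ring A is symmetric when seen from C4a, because C5 and C8a both carry oxygen and C6 and C8 both carry methoxy. A 2,4,6-tris(benzyloxy)-3,5-dimethoxyphenyl alkynyl ketone therefore has two identical ortho benzyloxy groups, either of which can become O1 while the other stays as the protected O5, and the electrophile that triggers the closure ends up on C3.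

## Retrosynthetic reasoning

**15 to 14.** The O–H bonds at O5 and O7 are traced back to O–benzyl bonds. Benzyl is chosen because hydrogenolysis removes it without touching aryl methyl ethers, and because the oxidation-prone polyphenol then appears only in the last step. The forward reaction has to cleave two aryl benzyl ethers and leave C2=C3 alone.

**14 to 13.** The C3–O bond is cut to a C3–I bond. Iodine is what the ring closure delivers at C3, and a carbon–iodine bond at an sp2 carbon is the natural handle for a copper-catalysed C–O coupling. The forward reaction must exchange iodide for methoxide next to the carbonyl without opening the pyranone at C2.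

**13 to 10 and 11.** O1–C2 and C3–I are cut together, which opens ring C to the alkynyl ketone 10 and the electrophile 11. Cutting here, and not at C4–C4a or O1–C8a, is what leaves a ring A piece symmetric about its acyl carbon, so the two ortho oxygens never have to be told apart. Forward, 11 must activate the triple bond, one ortho benzyloxy oxygen must close in the 6-endo mode onto the alkyne carbon that bears ring B, and that oxygen must give up its benzyl group.

**10 to 9, then to 5 and 8.** After adjusting the oxidation level to carbinol 9, the C4–C3 bond (carbonyl carbon to alkyne carbon) is cut to aldehyde 5 and acetylide 8. This joins two complete arene halves late. A 1,2-addition to a non-enolisable aldehyde tolerates the two ortho substituents better than an acylation of the crowded arene would. Forward, a clean addition and a mild oxidation of a propargylic, benzylic alcohol are needed.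

**8 to 7 to 6.** The alkyne carbon is removed by a one-carbon homologation in reverse. The dibromoalkene 7 stores the acetylide in a stable form and comes from the purchasable ring B aldehyde 6 in one step.

**5 to 3.** The C–CHO bond is cut at the only unsubstituted position of ring A, which is flanked by two benzyloxy groups and para to the third. Forward, this is an electrophilic formylation with no regiochemical choice.

**3 to 2 to 1.** The two C–OMe bonds are cut to C–Br bonds and these to C–H. The 1,3,5-trioxygenated pattern of 1 already holds the three benzyloxy oxygens in the right alternation, its ring positions are activated for halogenation, and 1 is taken from the catalogue. Forward, the steps are a double bromination and a double copper-mediated methoxylation at positions flanked by two ethers.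

## Alternatives that were turned down

Alternative 1: Ring C is cut at C4a–C4, C4–C3 and O1–C2, into the iodophenol 3,5-bis(benzyloxy)-2-iodo-4,6-dimethoxyphenol A2, the arylacetylene 1-ethynyl-2,4,5-trimethoxybenzene A3 and carbon monoxide A4. In the forward step a palladium–phosphine catalyst inserts into the C–I bond of A2 and takes up A4, and the acyl palladium species couples with A3. A secondary amine then mediates closure of the ortho-hydroxyaryl ynone to 5,7-bis(benzyloxy)-6,8-dimethoxy-2-(2,4,5-trimethoxyphenyl)-4H-chromen-4-one A1.

- For it: three bonds and C4 come from one operation, no carbinol oxidation is needed, and no stoichiometric electrophile is used. On convergence it is stronger than the chosen plan.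
- Against it: A1 has no substituent at C3, so the C3 oxygen would still cost a metalation, an oxidation and a methylation. A2 is unsymmetrical and needs one free hydroxyl beside the iodide among three otherwise equal oxygens, which means a desymmetrisation of ring A. Its C–I bond is flanked by two substituents on a very electron-rich ring, which slows oxidative addition to zerovalent palladium and gives the carbonyl-free coupling with 5-endo closure room to compete.
- In its place the chosen plan offers a symmetric ring A piece and a C3 handle set in the ring-closing step itself.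

Alternative 2: Ring B is cut at C5'–C6', C1'–C2' and C2'–C3', back to the alkyne 5,7-bis(benzyloxy)-2-ethynyl-3,6,8-trimethoxy-4H-chromen-4-one A5 and the carbene complex Cr(CO)5[C(OMe)C(OMe)=CH2] A6. Forward, a thermal Dötz benzannulation of A5 with A6 would give the 2'-phenol 5,7-bis(benzyloxy)-2-(2-hydroxy-4,5-dimethoxyphenyl)-3,6,8-trimethoxy-4H-chromen-4-one A7, whose O-methylation leads to 14.

- For it: the oxygen pattern of ring B is fixed by the mechanism, and the C3 methoxy group is present before the key step. On ring B regiocontrol it is as strong as any route.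
- Against it: ring B can be bought complete as 6, so building it spends steps on the easy half. A5 still needs all the ring A and ring C chemistry plus a C2 alkyne. That alkyne is conjugated to the pyranone and is an acceptor, a poor partner for insertion into a chromium carbene and open to conjugate addition. Chromium is stoichiometric, and the new para-alkoxyphenol ring is prone to over-oxidation when the metal is removed.
- In its place the chosen plan keeps all risk in one closure of ring C and uses no stoichiometric transition metal.

Alternative 3: Ring C is cut at C3–C4 and O1–C8a, into the ketone 2-methoxy-1-(2,4,5-trimethoxyphenyl)ethan-1-one A8 and the acid chloride 2,4-bis(benzyloxy)-6-bromo-3,5-dimethoxybenzoyl chloride A9. Forward, the lithium enolate of A8 is C-acylated by A9 to the diketone 1-[2,4-bis(benzyloxy)-6-bromo-3,5-dimethoxyphenyl]-2-methoxy-3-(2,4,5-trimethoxyphenyl)propane-1,3-dione A10. A monovalent copper salt then closes ring C in the same flask by O-arylation of its enolate, giving 5,7-bis(benzyloxy)-3,6,8-trimethoxy-2-(2,4,5-trimethoxyphenyl)-4H-chromen-4-one A11, which is the same substance as 14.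

- For it: the C3 methoxy group arrives with A8, no iodide has to be exchanged, and only the hydrogenolysis remains. On the endgame it is clearly stronger than the chosen plan.
- Against it: A9 is unsymmetrical, with bromine on one side of the acyl group and benzyloxy on the other, so ring A again has to be desymmetrised over several steps. C-acylation of an α-alkoxy enolate by a 2,6-disubstituted aroyl chloride competes with O-acylation, and A10 consumes base. The O-arylation must take place at a bromide flanked by a methoxy group and the acyl group.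
- In its place the chosen plan offers a symmetric ring A aldehyde that is three steps from a purchased triether, and bond formations that are either intramolecular or 1,2-additions, at the price of one extra step at C3.

Key step: step 7

Remark on the chemistry: 1,3,5-tris(benzyloxy)benzene 1 is assumed to be a purchased compound, and carbinol 9 is used as the racemate, since its only stereocenter is removed in step 6.

## Route

Step 1
Reactants: 1 1,3,5-tris(benzyloxy)benzene
Product: 2 1,3,5-tris(benzyloxy)-2,4-dibromobenzene
Conditions: NBS (2.05 equiv), CH2Cl2/MeCN, 0 °C→rt, dark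
Reagents that add atoms: N-bromosuccinimide, O=C1CCC(=O)N1Br
Why: Electrophilic aromatic bromination of a 1,3,5-trialkoxybenzene, whose three ring positions are equivalent and strongly activated; each bromine lowers the reactivity toward the next, so two equivalents under ionic conditions should stop at the dibromide without benzylic bromination.

Step 2
Reactants: 2 1,3,5-tris(benzyloxy)-2,4-dibromobenzene
Product: 3 1,3,5-tris(benzyloxy)-2,4-dimethoxybenzene
Conditions: NaOMe (10 equiv, 25% in MeOH), CuI (0.5 equiv), DMF, 110 °C
Reagents that add atoms: sodium methoxide, C[O-].[Na+]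
Why: Copper-mediated methoxylation of aryl bromides (Ullmann-type ether synthesis), the standard way to turn bromides flanked by alkoxy groups into methyl ethers; aryl benzyl ethers are inert to methoxide.

Step 3
Reactants: 3 1,3,5-tris(benzyloxy)-2,4-dimethoxybenzene
Product: 5 2,4,6-tris(benzyloxy)-3,5-dimethoxybenzaldehyde, via aryl iminium chloride 4 (not isolated)
Conditions: POCl3 (1.5 equiv), DMF, 0→50 °C; then aq. NaOAc
Reagents that add atoms: N,N-dimethylformamide, CN(C)C=O; water, O
Why: Vilsmeier–Haack formylation at the only unsubstituted ring position, which is ortho to two benzyloxy groups and para to the third; the iminium salt 4 is hydrolysed on buffered work-up, and the mild conditions should spare the benzyl ethers.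

Step 4
Reactants: 6 2,4,5-trimethoxybenzaldehyde
Product: 7 1-(2,2-dibromoethenyl)-2,4,5-trimethoxybenzene
Conditions: CBr4 (2 equiv), PPh3 (4 equiv), CH2Cl2, 0 °C
Reagents that add atoms: carbon tetrabromide, BrC(Br)(Br)Br
Why: First stage of the Corey–Fuchs reaction, a Wittig-type olefination by Ph3P=CBr2 made in the flask; 7 is a stable, storable precursor of the oxidation-prone arylacetylene.

Step 5
Reactants: 7 1-(2,2-dibromoethenyl)-2,4,5-trimethoxybenzene; 5 2,4,6-tris(benzyloxy)-3,5-dimethoxybenzaldehyde
Product: 9 rac-1-[2,4,6-tris(benzyloxy)-3,5-dimethoxyphenyl]-3-(2,4,5-trimethoxyphenyl)prop-2-yn-1-ol, via lithium acetylide 8 (not isolated)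
Conditions: n-BuLi (2.05 equiv), THF, −78→0 °C; then 5, −78→0 °C; H2O quench
Reagents that add atoms: none
Why: Second stage of the Corey–Fuchs reaction: bromine–lithium exchange, loss of LiBr with 1,2-shift (Fritsch–Buttenberg–Wiechell) and deprotonation by the second equivalent of n-BuLi give acetylide 8, which adds 1,2 to the hindered but non-enolisable aldehyde 5. The carbinol centre forms without control (racemate) and is removed in step 6.

Step 6
Reactants: 9 rac-1-[2,4,6-tris(benzyloxy)-3,5-dimethoxyphenyl]-3-(2,4,5-trimethoxyphenyl)prop-2-yn-1-ol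
Product: 10 1-[2,4,6-tris(benzyloxy)-3,5-dimethoxyphenyl]-3-(2,4,5-trimethoxyphenyl)prop-2-yn-1-one
Conditions: MnO2 (activated, excess), CH2Cl2, rt
Reagents that add atoms: none
Why: MnO2 oxidation of an alcohol that is both propargylic and benzylic; the neutral heterogeneous conditions leave the benzyl ethers, the alkyne and the electron-rich rings untouched.

Step 7
Reactants: 10 1-[2,4,6-tris(benzyloxy)-3,5-dimethoxyphenyl]-3-(2,4,5-trimethoxyphenyl)prop-2-yn-1-one; 11 iodine monochloride
Product: 13 5,7-bis(benzyloxy)-3-iodo-6,8-dimethoxy-2-(2,4,5-trimethoxyphenyl)-4H-chromen-4-one, via O1-benzyl oxonium chloride 12 (not isolated)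
Conditions: ICl (1.1 equiv, 1 M in CH2Cl2), CH2Cl2, −78 °C; aq. Na2S2O3
Reagents that add atoms: none
Why: ICl adds to the triple bond of 10 as an iodonium ion whose positive charge lies on the carbon attached to ring B (the later C2), because the 2'- and 4'-methoxy groups stabilise it there and the carbonyl disfavours charge on the other alkyne carbon. One of the two equivalent ortho benzyloxy oxygens of ring A attacks that carbon anti to iodine, which forms O1–C2 and C3–I and closes ring C in the 6-endo-dig mode to give oxonium salt 12. Chloride then removes the benzyl group from the oxonium oxygen by SN2 attack at the benzylic carbon, releasing benzyl chloride and the neutral chromone 13. The closest known reaction type is the ICl-induced cyclisation of 2-methoxyaryl alkynyl ketones to 3-iodochromones with loss of methyl chloride, and a benzyl group should depart more easily than methyl. No stereocenter is formed. The step needs 6-endo over 5-exo closure, which the polarisation of the iodonium ion toward C2 and the pyrylium-like stabilisation of 12 should secure; it needs closure by a ring A oxygen and not by the 2'-methoxy oxygen of ring B, which can only reach the carbonyl-bearing alkyne carbon where positive charge is disfavoured; and it needs attack on the alkyne before iodination of ring B, which the deactivation of that ring by the conjugated ynone, the small excess of ICl and the low temperature should provide. Since the two ortho ethers are the same, a single chromone is possible and the ether that is not used becomes the protected O5.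

Step 8
Reactants: 13 5,7-bis(benzyloxy)-3-iodo-6,8-dimethoxy-2-(2,4,5-trimethoxyphenyl)-4H-chromen-4-one
Product: 14 5,7-bis(benzyloxy)-3,6,8-trimethoxy-2-(2,4,5-trimethoxyphenyl)-4H-chromen-4-one
Conditions: CuI (20 mol%), 1,10-phenanthroline (40 mol%), Cs2CO3 (2 equiv), MeOH/toluene, 100 °C, sealed tube
Reagents that add atoms: methanol, CO
Why: Proposed new method: the C3–I bond of 13 is an alkenyl iodide that should add oxidatively to a phenanthroline-ligated monovalent copper methoxide and then eliminate the enol ether reductively, as in the copper-catalysed (Ullmann-type) etherification of aryl and alkenyl iodides with aliphatic alcohols, which is the closest known reaction type but is not established for the C3 iodide of a chromone; the 2-aryl group and the donor-rich ring A lower the electrophilicity of C2, and the weak carbonate base keeps free methoxide low, so conjugate attack and ring opening should stay behind the coupling.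

Step 9
Reactants: 14 5,7-bis(benzyloxy)-3,6,8-trimethoxy-2-(2,4,5-trimethoxyphenyl)-4H-chromen-4-one
Product: 15 5,7-dihydroxy-3,6,8-trimethoxy-2-(2,4,5-trimethoxyphenyl)-4H-chromen-4-one (5,7-dihydroxy-3,6,8,2',4',5'-hexamethoxyflavone)
Conditions: H2 (1 atm), 10% Pd/C, EtOAc/MeOH, rt
Reagents that add atoms: none
Why: Hydrogenolysis of the two aryl benzyl ethers; the tetrasubstituted, vinylogous-ester C2=C3 bond and the aryl methyl ethers should not be reduced at atmospheric pressure, and the free polyphenol is exposed only in this last step.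

## Compound list

1 | 1,3,5-tris(benzyloxy)benzene | c1ccc(COc2cc(OCc3ccccc3)cc(OCc3ccccc3)c2)cc1 | starting material
2 | 1,3,5-tris(benzyloxy)-2,4-dibromobenzene | Brc1c(OCc2ccccc2)cc(OCc2ccccc2)c(Br)c1OCc1ccccc1 | intermediate
3 | 1,3,5-tris(benzyloxy)-2,4-dimethoxybenzene | COc1c(OCc2ccccc2)cc(OCc2ccccc2)c(OC)c1OCc1ccccc1 | intermediate
4 | N-{[2,4,6-tris(benzyloxy)-3,5-dimethoxyphenyl]methylidene}-N-methylmethanaminium chloride | C[N+](C)=Cc1c(OCc2ccccc2)c(OC)c(OCc2ccccc2)c(OC)c1OCc1ccccc1.[Cl-] | intermediate
5 | 2,4,6-tris(benzyloxy)-3,5-dimethoxybenzaldehyde | O=Cc1c(OCc2ccccc2)c(OC)c(OCc2ccccc2)c(OC)c1OCc1ccccc1 | intermediate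
6 | 2,4,5-trimethoxybenzaldehyde | COc1cc(OC)c(C=O)cc1OC | starting material
7 | 1-(2,2-dibromoethenyl)-2,4,5-trimethoxybenzene | COc1cc(OC)c(C=C(Br)Br)cc1OC | intermediate
8 | lithium (2,4,5-trimethoxyphenyl)ethynide | COc1cc(OC)c(C#[C-])cc1OC.[Li+] | intermediate
9 | rac-1-[2,4,6-tris(benzyloxy)-3,5-dimethoxyphenyl]-3-(2,4,5-trimethoxyphenyl)prop-2-yn-1-ol (racemate) | COc1cc(OC)c(C#CC(O)c2c(OCc3ccccc3)c(OC)c(OCc3ccccc3)c(OC)c2OCc2ccccc2)cc1OC | intermediate
10 | 1-[2,4,6-tris(benzyloxy)-3,5-dimethoxyphenyl]-3-(2,4,5-trimethoxyphenyl)prop-2-yn-1-one | COc1cc(OC)c(C#CC(=O)c2c(OCc3ccccc3)c(OC)c(OCc3ccccc3)c(OC)c2OCc2ccccc2)cc1OC | intermediate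
11 | iodine monochloride | ClI | starting material
12 | 1-benzyl-5,7-bis(benzyloxy)-3-iodo-6,8-dimethoxy-4-oxo-2-(2,4,5-trimethoxyphenyl)-4H-chromen-1-ium chloride | COc1cc(OC)c(C2=C(I)C(=O)c3c(OCc4ccccc4)c(OC)c(OCc4ccccc4)c(OC)c3[O+]2Cc2ccccc2)cc1OC.[Cl-] | intermediate
13 | 5,7-bis(benzyloxy)-3-iodo-6,8-dimethoxy-2-(2,4,5-trimethoxyphenyl)-4H-chromen-4-one | COc1cc(OC)c(-c2oc3c(OC)c(OCc4ccccc4)c(OC)c(OCc4ccccc4)c3c(=O)c2I)cc1OC | intermediate
14 | 5,7-bis(benzyloxy)-3,6,8-trimethoxy-2-(2,4,5-trimethoxyphenyl)-4H-chromen-4-one | COc1cc(OC)c(-c2oc3c(OC)c(OCc4ccccc4)c(OC)c(OCc4ccccc4)c3c(=O)c2OC)cc1OC | intermediate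
15 | 5,7-dihydroxy-3,6,8-trimethoxy-2-(2,4,5-trimethoxyphenyl)-4H-chromen-4-one | COc1cc(OC)c(-c2oc3c(OC)c(O)c(OC)c(O)c3c(=O)c2OC)cc1OC | target

## Step count and least certain steps

Total: 9 steps. Longest linear sequence: 8 steps (steps 1 to 3 and 5 to 9, from 1 to 15). Step 4 is a one-step side branch that joins in step 5.

**Step 8 (Proposed new method).** The most likely failure is conjugate attack of methoxide at C2 with opening or contraction of the pyranone, or copper-mediated protodeiodination. Either could outrun C–O coupling at an alkenyl iodide crowded by the carbonyl and the ortho-substituted ring B. The fallback uses known chemistry, sets out from 13 and comes back at 14. Hydrodeiodination of 13 with Pd(PPh3)4 and HCO2Na in DMF would give 5,7-bis(benzyloxy)-6,8-dimethoxy-2-(2,4,5-trimethoxyphenyl)-4H-chromen-4-one F1, the same substance as A1. LDA in THF at −78 °C deprotonates C3 of the flavone to [5,7-bis(benzyloxy)-6,8-dimethoxy-4-oxo-2-(2,4,5-trimethoxyphenyl)-4H-chromen-3-yl]lithium F2. B(OMe)3 converts it into lithium [5,7-bis(benzyloxy)-6,8-dimethoxy-4-oxo-2-(2,4,5-trimethoxyphenyl)-4H-chromen-3-yl]trimethoxyborate F3. H2O2/AcOH in the same flask oxidises the C–B bond to the flavonol 5,7-bis(benzyloxy)-3-hydroxy-6,8-dimethoxy-2-(2,4,5-trimethoxyphenyl)-4H-chromen-4-one F4, and MeI/K2CO3 in acetone methylates F4 to 14.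

**Step 7 (key step).** Several processes can go wrong: iodination of ring B at C3', simple anti addition of ICl across the alkyne, closure in the 5-exo mode, or loss of further benzyl groups to the Lewis-acidic iodine species. The ketone is also twisted out of the plane of ring A by its two ortho substituents and may be slow to reach the coplanar arrangement the closure needs. The fallback separates ring closure from C3 functionalisation, sets out from 10 and comes back at 13. BCl3 (1 equiv, CH2Cl2, −78 °C) removes one of the two equivalent ortho benzyl groups under chelation control to give 1-[2,4-bis(benzyloxy)-6-hydroxy-3,5-dimethoxyphenyl]-3-(2,4,5-trimethoxyphenyl)prop-2-yn-1-one F5. DMAP in DMF closes the phenol onto the ynone in the 6-endo mode to 5,7-bis(benzyloxy)-6,8-dimethoxy-2-(2,4,5-trimethoxyphenyl)-4H-chromen-4-one F1. LDA at −78 °C gives [5,7-bis(benzyloxy)-6,8-dimethoxy-4-oxo-2-(2,4,5-trimethoxyphenyl)-4H-chromen-3-yl]lithium F2, and I2 converts it into 13.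

**Step 2.** Hydrodebromination can compete with the second substitution, and conversion may stall at bromides flanked by two alkoxy groups on a very electron-rich ring. The fallback uses no halide and no copper, sets out from 1 and comes back at 3. Vilsmeier formylation of 1 (POCl3/DMF) passes through N-{[2,4,6-tris(benzyloxy)phenyl]methylidene}-N-methylmethanaminium chloride F6 to 2,4,6-tris(benzyloxy)benzaldehyde F7. Baeyer–Villiger oxidation with mCPBA gives 2,4,6-tris(benzyloxy)phenyl formate F8, which KOH in MeOH/H2O cleaves to 2,4,6-tris(benzyloxy)phenol F9. MeI/K2CO3 then gives 1,3,5-tris(benzyloxy)-2-methoxybenzene F10. A second round of the same three operations leads through N-{[2,4,6-tris(benzyloxy)-3-methoxyphenyl]methylidene}-N-methylmethanaminium chloride F11, 2,4,6-tris(benzyloxy)-3-methoxybenzaldehyde F12 and 2,4,6-tris(benzyloxy)-3-methoxyphenyl formate F13 to 2,4,6-tris(benzyloxy)-3-methoxyphenol F14, whose methylation gives 3.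

**Step 3.** Electrophilic attack may be slow at a position screened by two benzyloxy groups, and the acidic medium can remove a benzyl group ortho to the new formyl group. The fallback reverses the polarity, sets out from 3 and comes back at 5. NBS brominates the free position to 1,3,5-tris(benzyloxy)-2-bromo-4,6-dimethoxybenzene F15. n-BuLi in THF at −78 °C exchanges bromine for lithium faster than it deprotonates the benzylic positions, giving [2,4,6-tris(benzyloxy)-3,5-dimethoxyphenyl]lithium F16. DMF traps it as lithium [2,4,6-tris(benzyloxy)-3,5-dimethoxyphenyl](dimethylamino)methanolate F17, which collapses to 5 on aqueous work-up.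

## Further compounds

F1 | step 8 | 5,7-bis(benzyloxy)-6,8-dimethoxy-2-(2,4,5-trimethoxyphenyl)-4H-chromen-4-one | COc1cc(OC)c(-c2cc(=O)c3c(OCc4ccccc4)c(OC)c(OCc4ccccc4)c(OC)c3o2)cc1OC
F2 | step 8 | [5,7-bis(benzyloxy)-6,8-dimethoxy-4-oxo-2-(2,4,5-trimethoxyphenyl)-4H-chromen-3-yl]lithium | COc1cc(OC)c(-c2oc3c(OC)c(OCc4ccccc4)c(OC)c(OCc4ccccc4)c3c(=O)c2[Li])cc1OC
F3 | step 8 | lithium [5,7-bis(benzyloxy)-6,8-dimethoxy-4-oxo-2-(2,4,5-trimethoxyphenyl)-4H-chromen-3-yl]trimethoxyborate | COc1cc(OC)c(-c2oc3c(OC)c(OCc4ccccc4)c(OC)c(OCc4ccccc4)c3c(=O)c2[B-](OC)(OC)OC)cc1OC.[Li+]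
F4 | step 8 | 5,7-bis(benzyloxy)-3-hydroxy-6,8-dimethoxy-2-(2,4,5-trimethoxyphenyl)-4H-chromen-4-one | COc1cc(OC)c(-c2oc3c(OC)c(OCc4ccccc4)c(OC)c(OCc4ccccc4)c3c(=O)c2O)cc1OC
F5 | step 7 | 1-[2,4-bis(benzyloxy)-6-hydroxy-3,5-dimethoxyphenyl]-3-(2,4,5-trimethoxyphenyl)prop-2-yn-1-one | COc1cc(OC)c(C#CC(=O)c2c(O)c(OC)c(OCc3ccccc3)c(OC)c2OCc2ccccc2)cc1OC
F6 | step 2 | N-{[2,4,6-tris(benzyloxy)phenyl]methylidene}-N-methylmethanaminium chloride | C[N+](C)=Cc1c(OCc2ccccc2)cc(OCc2ccccc2)cc1OCc1ccccc1.[Cl-]
F7 | step 2 | 2,4,6-tris(benzyloxy)benzaldehyde | O=Cc1c(OCc2ccccc2)cc(OCc2ccccc2)cc1OCc1ccccc1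
F8 | step 2 | 2,4,6-tris(benzyloxy)phenyl formate | O=COc1c(OCc2ccccc2)cc(OCc2ccccc2)cc1OCc1ccccc1
F9 | step 2 | 2,4,6-tris(benzyloxy)phenol | Oc1c(OCc2ccccc2)cc(OCc2ccccc2)cc1OCc1ccccc1
F10 | step 2 | 1,3,5-tris(benzyloxy)-2-methoxybenzene | COc1c(OCc2ccccc2)cc(OCc2ccccc2)cc1OCc1ccccc1
F11 | step 2 | N-{[2,4,6-tris(benzyloxy)-3-methoxyphenyl]methylidene}-N-methylmethanaminium chloride | COc1c(OCc2ccccc2)cc(OCc2ccccc2)c(C=[N+](C)C)c1OCc1ccccc1.[Cl-]
F12 | step 2 | 2,4,6-tris(benzyloxy)-3-methoxybenzaldehyde | COc1c(OCc2ccccc2)cc(OCc2ccccc2)c(C=O)c1OCc1ccccc1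
F13 | step 2 | 2,4,6-tris(benzyloxy)-3-methoxyphenyl formate | COc1c(OCc2ccccc2)cc(OCc2ccccc2)c(OC=O)c1OCc1ccccc1
F14 | step 2 | 2,4,6-tris(benzyloxy)-3-methoxyphenol | COc1c(OCc2ccccc2)cc(OCc2ccccc2)c(O)c1OCc1ccccc1
F15 | step 3 | 1,3,5-tris(benzyloxy)-2-bromo-4,6-dimethoxybenzene | COc1c(OCc2ccccc2)c(Br)c(OCc2ccccc2)c(OC)c1OCc1ccccc1
F16 | step 3 | [2,4,6-tris(benzyloxy)-3,5-dimethoxyphenyl]lithium | COc1c(OCc2ccccc2)c([Li])c(OCc2ccccc2)c(OC)c1OCc1ccccc1
F17 | step 3 | lithium [2,4,6-tris(benzyloxy)-3,5-dimethoxyphenyl](dimethylamino)methanolate | COc1c(OCc2ccccc2)c(C([O-])N(C)C)c(OCc2ccccc2)c(OC)c1OCc1ccccc1.[Li+]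
A1 | alternative 1 | 5,7-bis(benzyloxy)-6,8-dimethoxy-2-(2,4,5-trimethoxyphenyl)-4H-chromen-4-one | COc1cc(OC)c(-c2cc(=O)c3c(OCc4ccccc4)c(OC)c(OCc4ccccc4)c(OC)c3o2)cc1OC
A2 | alternative 1 | 3,5-bis(benzyloxy)-2-iodo-4,6-dimethoxyphenol | Oc1c(I)c(OCc2ccccc2)c(OC)c(OCc2ccccc2)c1OC
A3 | alternative 1 | 1-ethynyl-2,4,5-trimethoxybenzene | C#Cc1cc(OC)c(OC)cc1OC
A4 | alternative 1 | carbon monoxide | [C-]#[O+]
A5 | alternative 2 | 5,7-bis(benzyloxy)-2-ethynyl-3,6,8-trimethoxy-4H-chromen-4-one | C#Cc1oc2c(OC)c(OCc3ccccc3)c(OC)c(OCc3ccccc3)c2c(=O)c1OC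
A6 | alternative 2 | pentacarbonyl[methoxy(1-methoxyethenyl)methylidene]chromium, Cr(CO)5[C(OMe)C(OMe)=CH2] | COC(=C)C(OC)=[Cr](=C=O)(=C=O)(=C=O)(=C=O)=C=O
A7 | alternative 2 | 5,7-bis(benzyloxy)-2-(2-hydroxy-4,5-dimethoxyphenyl)-3,6,8-trimethoxy-4H-chromen-4-one | COc1cc(O)c(-c2oc3c(OC)c(OCc4ccccc4)c(OC)c(OCc4ccccc4)c3c(=O)c2OC)cc1OC
A8 | alternative 3 | 2-methoxy-1-(2,4,5-trimethoxyphenyl)ethan-1-one | COCC(=O)c1cc(OC)c(OC)cc1OC
A9 | alternative 3 | 2,4-bis(benzyloxy)-6-bromo-3,5-dimethoxybenzoyl chloride | O=C(Cl)c1c(Br)c(OC)c(OCc2ccccc2)c(OC)c1OCc1ccccc1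
A10 | alternative 3 | 1-[2,4-bis(benzyloxy)-6-bromo-3,5-dimethoxyphenyl]-2-methoxy-3-(2,4,5-trimethoxyphenyl)propane-1,3-dione | COC(C(=O)c1cc(OC)c(OC)cc1OC)C(=O)c1c(Br)c(OC)c(OCc2ccccc2)c(OC)c1OCc1ccccc1
A11 | alternative 3 | 5,7-bis(benzyloxy)-3,6,8-trimethoxy-2-(2,4,5-trimethoxyphenyl)-4H-chromen-4-one | COc1cc(OC)c(-c2oc3c(OC)c(OCc4ccccc4)c(OC)c(OCc4ccccc4)c3c(=O)c2OC)cc1OC
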